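The readings stem from a simulated flask with made-up constants; scatter was added.

all flasks: substrate 0.050 M
- beta: reagent in the second phase 0.035 M; run made earlier
- epsilon: reagent in the second phase 0.055 M; run made earlier
- maple: reagent in the second phase 0.0250 M; time 2.5 d; volume of the second phase over the first 0.50
- oak: reagent in the second phase 0.0475 M; time 2.5 d; volume of the second phase over the first 0.50

| run | time / d | target / % | substrate / % |
|---|---|---|---|
| beta | 0.417 | 7.0 | 92.8 |
| beta | 0.833 | 19.1 | 80.4 |
| beta | 1.25 | 27.9 | 71.9 |
| beta | 1.67 | 35.7 | 63.9 |
| beta | 2.00 | 40.6 | 58.6 |
| beta | 2.50 | 46.0 | 53.3 |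
| epsilon | 0.417 | 11.1 | 88.4 |
| epsilon | 0.833 | 27.8 | 73.4 |
| epsilon | 1.25 | 40.8 | 58.2 |
| epsilon | 1.67 | 52.4 | 47.1 |
| epsilon | 2.00 | 59.1 | 40.7 |
| epsilon | 2.50 | 66.0 | 32.6 |

(standard deviation of a reading: 0.5 percentage points)

- in the second phase: reagent in the second phase; everything else is in the first
- charges count per volume of the first phase; a concentration in a rate is the amount of a species over the volume of its own phase; every rate counts per litre of the first phase
- the earlier runs hold the two phases in the same ratio of volumes as the flask asked about
- a reading or a percentage of target counts all its forms, free or not

- the winner by amount of target, in percent of the substrate charged; "neither" if no more than 2 percentage points parts them (maple / oak / neither)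
- how much target is there at the end, in percent of the substrate charged: maple
- how much target is there at the end, in percent of the substrate charged: oak

1. A small charge of reagent in the second phase goes into maple. At one reagent per target, that charge is 0.500 of the substrate charge, so reagent is the limiting reagent in maple. Oak's charge is 0.950.

2. Beta, charged 0.700, holds 46.0% target at 2.50 d, so 0.657 of its reagent charge stands as target. This fraction is the spent share.

3. Epsilon, charged 1.10, has a spent share of 0.600. These two numbers seem not to go together: beta is short of reagent and epsilon of substrate, yet the shares lie close.

4. The earlier readings clear this up. At 1.67 d the shares are 0.510 for beta and 0.476 for epsilon, so both climb with time. From that reading to the last, beta's share climbs by 0.147, more than the 0.0570 that parts beta from epsilon at the end.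

5. My own reckoning takes the share as linear in the charge, which for oak is an interpolation between beta and epsilon and for maple an extrapolation below beta. Maple gets 0.686, hence 34.3% target. Oak gets 0.621, hence 59.0%. Oak leads by 25 percentage points, well past the margin.

6. The forecast names oak, with maple at 34% (31% to 37%) and oak at 59.5% (57% to 62%), holding that “the lag and the phase effects carry over”.

7. The flask gives oak: maple 34.6%, oak 59.5%.

    reagent in the reaction phase ⇌ reagent in the second phase, rate k1*([reagent in the reaction phase] - [reagent in the second phase]/K1) per volume of the first phase (partition coefficient = 1.30, kL = 6.80 × 10⁻⁶ s⁻¹)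
    reagent in the reaction phase + target → over-reacted product (k = 1.70 × 10⁻⁴ M⁻¹ s⁻¹)
    substrate + reagent in the reaction phase → target (k = 5.10 × 10⁻⁴ M⁻¹ s⁻¹)
    crystals ⇌ target, rate k4*(cs4 - [target]) while solid is left; crystals form when [target] > cs4 (solubility = 0.630 mM, k = 2.30 × 10⁻⁴ s⁻¹)

Oak's spent share is 0.626, lower than beta's 0.657, and maple's is 0.692. Oak read at 1.67 d holds 46.1%, and the shares of beta and epsilon at that time give 46.5%. Oak's target is held down in part because uptake of reagent in the second phase is slow and the run is short, and these two act together. Oak reaches 72.4% with fast uptake, and 90.9% after 25.0 d.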